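## The problem

6-Methyl-8-prenylnaringenin 17 is a flavanone: a chroman-4-one (ring C) fused to a phloroglucinol-type ring A, with a 4-hydroxyphenyl ring B on C2. Ring A carries no hydrogen: O5, O7 and O1 alternate with the C6 methyl group, the C8 prenyl group and the acyl carbon C4 on C4a. The two oxygens ortho to C4a must therefore be told apart, because exchanging O5 (next to the methyl) with O1 (next to the prenyl) gives the 8-methyl-6-prenyl isomer. C2 (S) is the only stereocentre, so nothing in the molecule can relay chirality to it and it must come from a chiral catalyst or reagent. C2 is also fragile: it is benzylic, ether-bearing and β to the C4 ketone, so base opens ring C by E1cB to the chalcone and recloses it without control, most easily once the 5-hydroxyl is free. The prenyl group rules out strong acid (cyclisation onto O7 to a chroman), electrophilic oxidants and hydrogenation, and the three phenols need protection that comes off close to neutrality. The structure offers one decisive opening: C2 is a CH bound to O1 and to ring B, so its precursor CH2, the methylene of a 4-oxygenated benzyl ether on O1, is an electron-rich C–H six atoms away from C3, and a carbene at C3, held on the C4 carbonyl, can insert into it, closing ring C and creating C2 in a single neutral step. A second asset is that the C6 methyl sits between two equivalent oxygens, so ring A can be traced to a symmetric phenol in which the O5/O1 question cannot arise.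

## Retrosynthesis

**17 ⇒ 16 (three O–Si bonds).** The last operation is limited to removing three triisopropylsilyl groups from the (S)-flavanone 16. Silyl ethers are preferred to methyl ethers (Lewis acid would cyclise the prenyl group), acetals (protic acid) and benzyl ethers (hydrogenolysis would reduce the prenyl alkene). Buffered fluoride is compatible with both the prenyl group and the base-sensitive C2. The forward step must not open ring C.

**16 ⇒ 15 (C2–C3).** Cutting C2–C3 turns ring C into the acyclic aryl diazomethyl ketone 15, whose O1 carries the 4-silyloxybenzyl group. The neighbouring cut, O1–C2 (oxa-Michael closure of a chalcone), is reversible and base-mediated, which is exactly the pathway that racemises flavanones. The carbene insertion is irreversible, neutral, and sets C2 in the same event that closes the ring. Compound 15 has no ring C and no stereocentre. The forward reaction has to distinguish the two enantiotopic benzylic hydrogens and prefer C–H insertion to attack on the O1 lone pair.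

**15 ⇒ 13 (C3=N2).** The diazo group is traced to the methyl ketone 13 by detrifluoroacetylative diazo transfer through the diketone 14. The alternative, acylation of a diazoalkane by a hindered aroyl chloride, needs acid-chloride formation next to an acid-labile benzyl ether; it is kept as a reserve. Compound 13 has a single enolisable position, so the forward step only needs clean kinetic enolisation.

**13 ⇒ 11 (C4a–C4).** The acetyl group is disconnected to the aryl bromide 11, through aryllithium 12 and a Weinreb-type acetyl donor. Friedel–Crafts or Fries acylation is excluded by the prenyl alkene and by the electron-rich benzyl ether. The precursor 11 lacks the carbonyl and is stable to the organometallic step that precedes it.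

**11 ⇒ 8 + 9 (C8–C1 of the prenyl group).** The prenyl group is cut back to the symmetric dibromide 8 and prenyl bromide 9, via aryllithium 10 and copper-mediated allylic substitution. Because the two bromines of 8 are equivalent, the first exchange can only give one product. Electrophilic C-prenylation of a phloroglucinol nucleus would bring O- versus C-alkylation and over-alkylation. The forward step must exchange exactly one bromine and deliver the linear (not the 1,1-dimethylallyl) isomer.

**8 ⇒ 5 + 7 (O1–CH2).** The benzyl ether is disconnected to the 2,6-dibromophenol 5 and the silyl-protected benzyl alcohol 7, joined by Mitsunobu etherification; 7 comes from 4-hydroxybenzyl alcohol 6 in one step. This brings in C2 and all of ring B as a trivial fragment and avoids the corresponding benzyl bromide, a labile quinone-methide precursor, and the carbonate bases that threaten aryl silyl ethers. The acidity of 5 makes it a good Mitsunobu partner.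

**5 ⇒ 4 ⇒ 2 ⇒ 1 (two C–Br bonds, then the C–O bond at the future C8a).** Dibromide 5 comes from the symmetric phenol 4 by bromination at its two equivalent ortho positions. Phenol 4 comes from the bis-silyl ether 2 of 2-methylresorcinol 1 by iridium-catalysed C–H borylation at the only unhindered ring position and oxidation of boronate 3. The third oxygen is thus introduced last and free, while the two oxygens flanking the methyl are already protected. A ring that already held all three oxygens would demand leaving free exactly the one hydroxyl that reacts first. The forward sequence relies on steric control of the borylation.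

## Roads not taken

**Alternative 1:** Ring C is cut at C4a–C4, C4–C3 and O1–C2. In the forward sense PdCl2(PPh3)2 and an amine would join three components: the ortho-iodophenol 2-iodo-3,5-bis(methoxymethoxy)-4-methyl-6-prenylphenol A2, the arylacetylene 1-ethynyl-4-(methoxymethoxy)benzene A3 and carbon monoxide A4. Oxidative addition into the C–I bond of A2, insertion of A4 and coupling with A3 would give an ynone, which closes 6-endo to the flavone 5,7-bis(methoxymethoxy)-2-[4-(methoxymethoxy)phenyl]-6-methyl-8-prenylchromen-4-one A1. C2 would then be created by catalytic asymmetric reduction of the C2–C3 double bond of A1, followed by acetal removal.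
- Merits: it is highly convergent, forms three bonds and ring C in one operation and uses no diazo compound. A3 is a simple alkyne, A4 costs nothing, and A1 is flat, robust and cannot racemise.
- Weak points: A2 needs the same fully substituted ring A as bromide 11 and is no easier to make. The ynone can also close 5-exo to an aurone. The reduction of A1 must act on a poorly electrophilic vinylogous ester beside a peri O5 substituent, spare the prenyl alkene, stop at the ketone, and pass through an enolate that can open ring C. The final acetal cleavage needs protic acid next to the prenyl group.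
- Comparison: in convergence and in the safety of its intermediates Alternative 1 is the better plan. The chosen route sets against this that ring closure and stereocentre arise together under neutral conditions, that no step has to distinguish between two alkenes, and that deprotection uses buffered fluoride.

**Alternative 2:** Ring A is cut at C8–C8a, C6–C7 and C4a–C8a (Danheiser benzannulation). Heating 2-methyl-3-(triisopropylsilyloxy)cyclobut-2-en-1-one A6 gives a vinylketene. It adds to the siloxyalkyne triisopropyl[(5-methylhex-4-en-1-yn-1-yl)oxy]silane A7 by [2+2] cycloaddition, four-electron ring opening and six-electron closure. The product is 4-methyl-2-prenyl-3,5-bis(triisopropylsilyloxy)phenol A5.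
- Merits: the substitution pattern of ring A is written into two small fragments, the prenyl group arrives without organometallic allylation, and the only free hydroxyl of A5 is O1. In regiochemical security it equals the symmetric-phenol route.
- Weak points: A6 and A7 are moisture-sensitive and each needs several steps. The thermal step invites silyl migration. The step solves only ring A: C4a still lacks its carbon, and ring C and C2 remain to be made by some other key step.
- Comparison: the chosen route reaches the equivalent stage (bromide 11) from 2-methylresorcinol 1 through robust reactions on symmetric intermediates, and keeps the stereo-defining step as the centre of the plan. A5 remains valuable as an entry point if the copper-mediated prenylation fails.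

**Alternative 3:** Ring A is cut at C4a–C5. Base would convert methyl 2,7-dimethyl-4-{(2S)-2-[4-(methoxymethoxy)phenyl]-4-oxo-3,4-dihydro-2H-pyran-6-yl}-3-oxooct-6-enoate A9 into an extended enolate. Its C4a attacks the ester carbonyl, and loss of the alkoxide and enolisation give (S)-4'-O-methoxymethyl-6-methyl-8-prenylnaringenin A8.
- Merits: C2 is installed early by an asymmetric hetero-Diels–Alder reaction, a more dependable source of enantiopurity than an acceptor-carbene insertion; this advantage is real. Ring A forms with every substituent fixed by the chain, and only one protecting group is needed.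
- Weak points: A9 is a branched tricarbonyl chain attached to C6 of a dihydropyranone, laborious to assemble and open to other condensation modes (aldol, O-acylation, pyrone formation). The base needed for the Claisen step is the reagent that opens both the dihydropyranone of A9 and the 5-hydroxyflavanone A8 by E1cB, so the stereocentre is exposed at the worst moment. The acetal of A8 then needs acid.
- Comparison: the chosen route concedes the more reliable origin of chirality. In return it creates C2 late and exposes it afterwards only to pyridine-buffered HF.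

Key step: step 9

Assumption: Rh2(PTTL)4, dirhodium tetrakis(N-phthaloyl-tert-leucinate), is used as the enantiomer that delivers the (2S) product.

## Route

Step 1
Reactants: 1 2-methylresorcinol
Product: 2 2-methyl-1,3-bis(triisopropylsilyloxy)benzene
Conditions: TIPSCl (2.4 equiv), imidazole, DMF, rt → 40 °C
Reagents that add atoms: chlorotriisopropylsilane, CC(C)[Si](Cl)(C(C)C)C(C)C
Why: Imidazole-promoted O-silylation of both phenols; each hydroxyl has only one ortho substituent, so the bulky silyl chloride is accepted, and the resulting groups later shield C4 and C6.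

Step 2
Reactants: 2 2-methyl-1,3-bis(triisopropylsilyloxy)benzene
Product: 4 4-methyl-3,5-bis(triisopropylsilyloxy)phenol, via aryl pinacol boronate 3 (not isolated)
Conditions: [Ir(OMe)(cod)]2 (1.5 mol %), 4,4'-di-tert-butyl-2,2'-bipyridine (3 mol %), B2pin2, THF, 80 °C; then KHSO5 (as its triple salt with KHSO4 and K2SO4), acetone/H2O, rt
Reagents that add atoms: bis(pinacolato)diboron, CC1(C)OB(OC1(C)C)B1OC(C)(C)C(C)(C)O1 (boron, carried only by intermediate 3); potassium peroxymonosulfate, [K+].[O-]S(=O)(=O)OO (the new hydroxyl oxygen)
Why: Iridium-catalysed aromatic C–H borylation is governed by sterics and should attack C5, the only ring C–H without an ortho substituent; one-pot oxidation of the C–B bond (borylation/oxidation route to meta-substituted phenols) then gives the symmetric phenol.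

Step 3
Reactants: 4 4-methyl-3,5-bis(triisopropylsilyloxy)phenol
Product: 5 2,6-dibromo-4-methyl-3,5-bis(triisopropylsilyloxy)phenol
Conditions: NBS (2.05 equiv), CH2Cl2, −40 → 0 °C
Reagents that add atoms: N-bromosuccinimide, O=C1CCC(=O)N1Br
Why: Electrophilic aromatic bromination; the two free positions are equivalent, each ortho to the hydroxyl and ortho/para to the silyloxy groups, and the para position is blocked by methyl, so exhaustive ortho-bromination is the only outcome.

Step 4
Reactants: 6 4-hydroxybenzyl alcohol
Product: 7 4-(triisopropylsilyloxy)benzyl alcohol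
Conditions: NaH (1.0 equiv), THF/DMF, 0 °C; TIPSCl (1.0 equiv), 0 °C → rt
Reagents that add atoms: chlorotriisopropylsilane, CC(C)[Si](Cl)(C(C)C)C(C)C
Why: Chemoselective O-silylation through the phenoxide; one equivalent of base deprotonates only the phenol (about five pKa units more acidic than the benzylic alcohol), and the neutral alcohol does not compete for the hindered silyl chloride.

Step 5
Reactants: 5 2,6-dibromo-4-methyl-3,5-bis(triisopropylsilyloxy)phenol; 7 4-(triisopropylsilyloxy)benzyl alcohol
Product: 8 1,3-dibromo-5-methyl-4,6-bis(triisopropylsilyloxy)-2-{[4-(triisopropylsilyloxy)benzyl]oxy}benzene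
Conditions: PPh3, DIAD, THF, 0 °C → rt
Reagents that add atoms: none
Why: Mitsunobu etherification; the 2,6-dibromophenol is acidic enough to protonate the betaine cleanly and the primary, electron-rich benzylic alcohol is an ideal electrophile, so the O1–CH2 bond forms without base and without a labile benzyl halide.

Step 6
Reactants: 8 1,3-dibromo-5-methyl-4,6-bis(triisopropylsilyloxy)-2-{[4-(triisopropylsilyloxy)benzyl]oxy}benzene; 9 prenyl bromide
Product: 11 1-bromo-5-methyl-3-(3-methylbut-2-en-1-yl)-4,6-bis(triisopropylsilyloxy)-2-{[4-(triisopropylsilyloxy)benzyl]oxy}benzene, via aryllithium 10 (not isolated)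
Conditions: n-BuLi (1.0 equiv), THF, −78 °C; CuBr·SMe2 (0.2 equiv); 9, −78 → −20 °C
Reagents that add atoms: n-butyllithium, [Li]CCCC (lithium, carried only by intermediate 10)
Why: Bromine–lithium exchange on a symmetric dibromide stops after one exchange and can give only one monolithio species (no ring hydrogen, hence no halogen migration); copper-mediated allylic substitution of the arylmetal with prenyl bromide should occur at the primary carbon and give the linear prenyl arene.

Step 7
Reactants: 11 1-bromo-5-methyl-3-(3-methylbut-2-en-1-yl)-4,6-bis(triisopropylsilyloxy)-2-{[4-(triisopropylsilyloxy)benzyl]oxy}benzene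
Product: 13 1-[3-methyl-5-(3-methylbut-2-en-1-yl)-2,4-bis(triisopropylsilyloxy)-6-{[4-(triisopropylsilyloxy)benzyl]oxy}phenyl]ethan-1-one, via aryllithium 12 (not isolated)
Conditions: n-BuLi (1.05 equiv), THF, −78 °C; MeC(O)N(OMe)Me, −78 → 0 °C; H2O
Reagents that add atoms: n-butyllithium, [Li]CCCC (lithium, carried only by intermediate 12); N-methoxy-N-methylacetamide, CC(=O)N(C)OC
Why: Bromine–lithium exchange followed by Weinreb ketone synthesis; the chelated tetrahedral adduct survives until work-up, so the methyl ketone is released only when no organolithium is left and over-addition is excluded.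

Step 8
Reactants: 13 1-[3-methyl-5-(3-methylbut-2-en-1-yl)-2,4-bis(triisopropylsilyloxy)-6-{[4-(triisopropylsilyloxy)benzyl]oxy}phenyl]ethan-1-one
Product: 15 2-diazo-1-[3-methyl-5-(3-methylbut-2-en-1-yl)-2,4-bis(triisopropylsilyloxy)-6-{[4-(triisopropylsilyloxy)benzyl]oxy}phenyl]ethan-1-one, via trifluoroacetyl diketone 14 (not isolated)
Conditions: LiN(SiMe3)2, THF, −78 °C; CF3CO2CH2CF3, −78 °C; cold dilute aq. HCl wash; then MsN3, Et3N, H2O (1 equiv), MeCN, rt
Reagents that add atoms: 2,2,2-trifluoroethyl trifluoroacetate, O=C(OCC(F)(F)F)C(F)(F)F (trifluoroacetyl group, carried only by intermediate 14); methanesulfonyl azide, CS(=O)(=O)N=[N+]=[N-]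
Why: Detrifluoroacetylative diazo transfer: kinetic enolisation of the only acidic position and Claisen-type trifluoroacetylation activate the methyl group, and Regitz-type transfer from the sulfonyl azide then expels the trifluoroacetyl group as its sulfonamide, leaving the terminal diazoketone under conditions that the silyl ethers, the benzyl ether and the prenyl group tolerate.

Step 9
Reactants: 15 2-diazo-1-[3-methyl-5-(3-methylbut-2-en-1-yl)-2,4-bis(triisopropylsilyloxy)-6-{[4-(triisopropylsilyloxy)benzyl]oxy}phenyl]ethan-1-one
Product: 16 (2S)-6-methyl-8-(3-methylbut-2-en-1-yl)-5,7-bis(triisopropylsilyloxy)-2-[4-(triisopropylsilyloxy)phenyl]chroman-4-one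
Conditions: Rh2(PTTL)4 (2 mol %, the enantiomer that gives the 2S flavanone), CH2Cl2, 0 °C, slow addition of 15
Reagents that add atoms: none
Why: The dirhodium tetracarboxylate adds to the diazo carbon of 15, dinitrogen leaves and an electrophilic rhodium carbene is formed at C3. The carbene inserts into one benzylic C–H bond of the O1–CH2 group through a concerted, asynchronous three-centre transition state with hydride-transfer character, the developing positive charge at C2 being stabilised by the O1 lone pair and the para-silyloxyphenyl ring; this forms C2–C3 and releases the catalyst. The closest known reaction type is the dirhodium carboxylate-catalysed intramolecular C–H insertion of ortho-alkoxyaryl α-diazoketones to chroman-4-ones, together with the enantioselective insertions of diazocarbonyl compounds under N-phthaloyl amino acid-derived dirhodium catalysts. Ring C closes by 1,6-insertion through a six-membered cyclic transition state; a five-membered closure is impossible because the fifth atom from the carbene is O1, which bears no hydrogen. C2 is set by catalyst control alone: the chiral pocket formed by the four N-phthaloyl-tert-leucinate ligands distinguishes the two enantiotopic benzylic hydrogens, and no other stereocentre is present to interfere. The step needs chemoselectivity for insertion over attack on the O1 lone pair (five-membered oxonium ylide, then Stevens [1,2]-benzyl shift to a benzofuranone); the doubly activated C–H bond, a carboxylate-ligated rhodium catalyst instead of a copper salt such as Cu(acac)2, a non-coordinating solvent and low temperature all favour insertion. O5 carries a bulky, weakly basic silyl ether with no C–H within reach, the prenyl alkene on C8 cannot reach C3 across ring A, and slow addition keeps the diazoketone dilute so that intermolecular cyclopropanation and carbene dimerisation stay minor.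

Step 10
Reactants: 16 (2S)-6-methyl-8-(3-methylbut-2-en-1-yl)-5,7-bis(triisopropylsilyloxy)-2-[4-(triisopropylsilyloxy)phenyl]chroman-4-one
Product: 17 (2S)-5,7-dihydroxy-2-(4-hydroxyphenyl)-6-methyl-8-(3-methylbut-2-en-1-yl)chroman-4-one (6-methyl-8-prenylnaringenin)
Conditions: HF·pyridine, pyridine, THF, 0 °C → rt
Reagents that add atoms: none
Why: Fluoride-induced cleavage of the three aryl silyl ethers; the pyridine-buffered medium is not basic enough to open ring C by E1cB, so C2 keeps its configuration, and not acidic enough to cyclise the prenyl group onto O7.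

## Compound list

1 | 2-methylresorcinol | Cc1c(O)cccc1O | starting material
2 | 2-methyl-1,3-bis(triisopropylsilyloxy)benzene | Cc1c(O[Si](C(C)C)(C(C)C)C(C)C)cccc1O[Si](C(C)C)(C(C)C)C(C)C | intermediate
3 | 2-[4-methyl-3,5-bis(triisopropylsilyloxy)phenyl]-4,4,5,5-tetramethyl-1,3,2-dioxaborolane | Cc1c(O[Si](C(C)C)(C(C)C)C(C)C)cc(B2OC(C)(C)C(C)(C)O2)cc1O[Si](C(C)C)(C(C)C)C(C)C | intermediate (not isolated)
4 | 4-methyl-3,5-bis(triisopropylsilyloxy)phenol | Cc1c(O[Si](C(C)C)(C(C)C)C(C)C)cc(O)cc1O[Si](C(C)C)(C(C)C)C(C)C | intermediate
5 | 2,6-dibromo-4-methyl-3,5-bis(triisopropylsilyloxy)phenol | Cc1c(O[Si](C(C)C)(C(C)C)C(C)C)c(Br)c(O)c(Br)c1O[Si](C(C)C)(C(C)C)C(C)C | intermediate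
6 | 4-hydroxybenzyl alcohol | OCc1ccc(O)cc1 | starting material
7 | 4-(triisopropylsilyloxy)benzyl alcohol | OCc1ccc(O[Si](C(C)C)(C(C)C)C(C)C)cc1 | intermediate
8 | 1,3-dibromo-5-methyl-4,6-bis(triisopropylsilyloxy)-2-{[4-(triisopropylsilyloxy)benzyl]oxy}benzene | Cc1c(O[Si](C(C)C)(C(C)C)C(C)C)c(Br)c(OCc2ccc(O[Si](C(C)C)(C(C)C)C(C)C)cc2)c(Br)c1O[Si](C(C)C)(C(C)C)C(C)C | intermediate
9 | prenyl bromide (1-bromo-3-methylbut-2-ene) | CC(C)=CCBr | starting material
10 | {3-bromo-5-methyl-4,6-bis(triisopropylsilyloxy)-2-[4-(triisopropylsilyloxy)benzyloxy]phenyl}lithium | Cc1c(O[Si](C(C)C)(C(C)C)C(C)C)c([Li])c(OCc2ccc(O[Si](C(C)C)(C(C)C)C(C)C)cc2)c(Br)c1O[Si](C(C)C)(C(C)C)C(C)C | intermediate (not isolated)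
11 | 1-bromo-5-methyl-3-(3-methylbut-2-en-1-yl)-4,6-bis(triisopropylsilyloxy)-2-{[4-(triisopropylsilyloxy)benzyl]oxy}benzene | Cc1c(O[Si](C(C)C)(C(C)C)C(C)C)c(CC=C(C)C)c(OCc2ccc(O[Si](C(C)C)(C(C)C)C(C)C)cc2)c(Br)c1O[Si](C(C)C)(C(C)C)C(C)C | intermediate
12 | {3-methyl-5-(3-methylbut-2-en-1-yl)-2,4-bis(triisopropylsilyloxy)-6-[4-(triisopropylsilyloxy)benzyloxy]phenyl}lithium | Cc1c(O[Si](C(C)C)(C(C)C)C(C)C)c(CC=C(C)C)c(OCc2ccc(O[Si](C(C)C)(C(C)C)C(C)C)cc2)c([Li])c1O[Si](C(C)C)(C(C)C)C(C)C | intermediate (not isolated)
13 | 1-[3-methyl-5-(3-methylbut-2-en-1-yl)-2,4-bis(triisopropylsilyloxy)-6-{[4-(triisopropylsilyloxy)benzyl]oxy}phenyl]ethan-1-one | CC(=O)c1c(O[Si](C(C)C)(C(C)C)C(C)C)c(C)c(O[Si](C(C)C)(C(C)C)C(C)C)c(CC=C(C)C)c1OCc1ccc(O[Si](C(C)C)(C(C)C)C(C)C)cc1 | intermediate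
14 | 4,4,4-trifluoro-1-[3-methyl-5-(3-methylbut-2-en-1-yl)-2,4-bis(triisopropylsilyloxy)-6-{[4-(triisopropylsilyloxy)benzyl]oxy}phenyl]butane-1,3-dione | O=C(CC(=O)C(F)(F)F)c1c(O[Si](C(C)C)(C(C)C)C(C)C)c(C)c(O[Si](C(C)C)(C(C)C)C(C)C)c(CC=C(C)C)c1OCc1ccc(O[Si](C(C)C)(C(C)C)C(C)C)cc1 | intermediate (not isolated)
15 | 2-diazo-1-[3-methyl-5-(3-methylbut-2-en-1-yl)-2,4-bis(triisopropylsilyloxy)-6-{[4-(triisopropylsilyloxy)benzyl]oxy}phenyl]ethan-1-one | [N-]=[N+]=CC(=O)c1c(O[Si](C(C)C)(C(C)C)C(C)C)c(C)c(O[Si](C(C)C)(C(C)C)C(C)C)c(CC=C(C)C)c1OCc1ccc(O[Si](C(C)C)(C(C)C)C(C)C)cc1 | intermediate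
16 | (2S)-6-methyl-8-(3-methylbut-2-en-1-yl)-5,7-bis(triisopropylsilyloxy)-2-[4-(triisopropylsilyloxy)phenyl]chroman-4-one | CC(C)=CCc1c(O[Si](C(C)C)(C(C)C)C(C)C)c(C)c(O[Si](C(C)C)(C(C)C)C(C)C)c2c1O[C@H](c1ccc(O[Si](C(C)C)(C(C)C)C(C)C)cc1)CC2=O | intermediate
17 | (2S)-5,7-dihydroxy-2-(4-hydroxyphenyl)-6-methyl-8-(3-methylbut-2-en-1-yl)chroman-4-one (6-methyl-8-prenylnaringenin) | CC(C)=CCc1c(O)c(C)c(O)c2c1O[C@H](c1ccc(O)cc1)CC2=O | target

## Step count and least certain steps

Total: 10 steps. Longest linear sequence: 9 steps (1, 2, 3, 5, 6, 7, 8, 9, 10 from 2-methylresorcinol); step 4 prepares the benzyl alcohol 7.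

**Step 9 (key step).**
- Main risk: weak discrimination between the two enantiotopic benzylic hydrogens. An acceptor-only carbene is very reactive and reaches its transition state early, far from the chiral ligand wall.
- Second risk: diversion of the carbene onto the O1 lone pair, followed by a [1,2]-benzyl shift.
- Third risk: slow insertion, because the carbonyl has to rotate towards the plane of ring A against the peri silyl ether on O5.
- Fallback: it sets out from 15 and returns at 16, and separates ring closure from stereocontrol. Compound 15 is decomposed with achiral Rh2(OAc)4 in CH2Cl2 to racemic 6-methyl-8-(3-methylbut-2-en-1-yl)-5,7-bis(triisopropylsilyloxy)-2-[4-(triisopropylsilyloxy)phenyl]chroman-4-one F1. F1 is then resolved kinetically by asymmetric transfer hydrogenation with RuCl[(R,R)-TsDPEN](p-cymene) and HCO2H/Et3N in ethyl acetate. The catalyst antipode is chosen so that it consumes the (2R)-ketone; by the usual model for aryl ketones this is the (R,R)-ligand. The (2R)-ketone is reduced to (2R,4R)-6-methyl-8-(3-methylbut-2-en-1-yl)-5,7-bis(triisopropylsilyloxy)-2-[4-(triisopropylsilyloxy)phenyl]chroman-4-ol F2, which is removed by chromatography, leaving 16. Partly enriched 16 from step 9 can be upgraded in the same way.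

**Step 6.**
- Main risk: anionic migration of a triisopropylsilyl group from oxygen to the neighbouring lithiated carbon (retro-Brook shift) before the copper step.
- Second risk: allylic transposition during the coupling, which would give the 1,1-dimethylallyl isomer.
- Third risk: proton transfer from the benzylic ether methylene to the aryl anion on warming.
- Fallback: it sets out from 4 and returns at 11, and avoids an aryl anion beside a silyl ether at this stage. The sodium phenoxide of 4 (NaH, toluene) is C-alkylated at an ortho position with 9 in the non-polar medium to give 4-methyl-2-(3-methylbut-2-en-1-yl)-3,5-bis(triisopropylsilyloxy)phenol F3 (identical with A5). The one remaining ring position is brominated (NBS, 1 equiv, CH2Cl2, −78 °C) to 2-bromo-4-methyl-6-(3-methylbut-2-en-1-yl)-3,5-bis(triisopropylsilyloxy)phenol F4. Mitsunobu etherification of F4 with 7 (PPh3, DIAD, THF) gives 11.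

**Step 7.**
- Main risk: proton transfer from the α-hydrogens of the acetamide to the hindered, doubly ortho-substituted aryllithium, which would return the debrominated arene instead of the ketone.
- Second risk: the same silyl migration as in step 6.
- Fallback: it sets out from 11 and returns at 13. Aryllithium 12 is trapped with acetaldehyde, a far faster electrophile, to give racemic 1-[3-methyl-5-(3-methylbut-2-en-1-yl)-2,4-bis(triisopropylsilyloxy)-6-{[4-(triisopropylsilyloxy)benzyl]oxy}phenyl]ethan-1-ol F5. F5 is oxidised with Dess–Martin periodinane (NaHCO3, CH2Cl2) to 13.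

**Step 8.**
- Main risk: incomplete trifluoroacetylation of the crowded enolate, or sluggish diazo transfer to a diketone whose aroyl group is twisted out of conjugation by two ortho substituents, with slow loss of silyl groups during the prolonged amine/water treatment.
- Fallback: it sets out from 11, bypasses 13 and returns at 15. Aryllithium 12 is carboxylated with CO2 to 3-methyl-5-(3-methylbut-2-en-1-yl)-2,4-bis(triisopropylsilyloxy)-6-{[4-(triisopropylsilyloxy)benzyl]oxy}benzoic acid F6. F6 is converted under neutral conditions with 1-chloro-N,N,2-trimethylprop-1-en-1-amine (CH2Cl2, 0 °C) into 3-methyl-5-(3-methylbut-2-en-1-yl)-2,4-bis(triisopropylsilyloxy)-6-{[4-(triisopropylsilyloxy)benzyl]oxy}benzoyl chloride F7. Acylation of excess diazomethane by F7 (Et2O, 0 °C) gives 15.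

## Further compounds

F1 | step 9 | racemic 6-methyl-8-(3-methylbut-2-en-1-yl)-5,7-bis(triisopropylsilyloxy)-2-[4-(triisopropylsilyloxy)phenyl]chroman-4-one | CC(C)=CCc1c(O[Si](C(C)C)(C(C)C)C(C)C)c(C)c(O[Si](C(C)C)(C(C)C)C(C)C)c2c1OC(c1ccc(O[Si](C(C)C)(C(C)C)C(C)C)cc1)CC2=O
F2 | step 9 | (2R,4R)-6-methyl-8-(3-methylbut-2-en-1-yl)-5,7-bis(triisopropylsilyloxy)-2-[4-(triisopropylsilyloxy)phenyl]chroman-4-ol | CC(C)=CCc1c(O[Si](C(C)C)(C(C)C)C(C)C)c(C)c(O[Si](C(C)C)(C(C)C)C(C)C)c2c1O[C@@H](c1ccc(O[Si](C(C)C)(C(C)C)C(C)C)cc1)C[C@H]2O
F3 | step 6 | 4-methyl-2-(3-methylbut-2-en-1-yl)-3,5-bis(triisopropylsilyloxy)phenol | CC(C)=CCc1c(O)cc(O[Si](C(C)C)(C(C)C)C(C)C)c(C)c1O[Si](C(C)C)(C(C)C)C(C)C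
F4 | step 6 | 2-bromo-4-methyl-6-(3-methylbut-2-en-1-yl)-3,5-bis(triisopropylsilyloxy)phenol | CC(C)=CCc1c(O)c(Br)c(O[Si](C(C)C)(C(C)C)C(C)C)c(C)c1O[Si](C(C)C)(C(C)C)C(C)C
F5 | step 7 | racemic 1-[3-methyl-5-(3-methylbut-2-en-1-yl)-2,4-bis(triisopropylsilyloxy)-6-{[4-(triisopropylsilyloxy)benzyl]oxy}phenyl]ethan-1-ol | CC(O)c1c(O[Si](C(C)C)(C(C)C)C(C)C)c(C)c(O[Si](C(C)C)(C(C)C)C(C)C)c(CC=C(C)C)c1OCc1ccc(O[Si](C(C)C)(C(C)C)C(C)C)cc1
F6 | step 8 | 3-methyl-5-(3-methylbut-2-en-1-yl)-2,4-bis(triisopropylsilyloxy)-6-{[4-(triisopropylsilyloxy)benzyl]oxy}benzoic acid | OC(=O)c1c(O[Si](C(C)C)(C(C)C)C(C)C)c(C)c(O[Si](C(C)C)(C(C)C)C(C)C)c(CC=C(C)C)c1OCc1ccc(O[Si](C(C)C)(C(C)C)C(C)C)cc1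
F7 | step 8 | 3-methyl-5-(3-methylbut-2-en-1-yl)-2,4-bis(triisopropylsilyloxy)-6-{[4-(triisopropylsilyloxy)benzyl]oxy}benzoyl chloride | ClC(=O)c1c(O[Si](C(C)C)(C(C)C)C(C)C)c(C)c(O[Si](C(C)C)(C(C)C)C(C)C)c(CC=C(C)C)c1OCc1ccc(O[Si](C(C)C)(C(C)C)C(C)C)cc1
A1 | alternative 1 | 5,7-bis(methoxymethoxy)-2-[4-(methoxymethoxy)phenyl]-6-methyl-8-prenylchromen-4-one | CC(C)=CCc1c(OCOC)c(C)c(OCOC)c2c1oc(-c1ccc(OCOC)cc1)cc2=O
A2 | alternative 1 | 2-iodo-3,5-bis(methoxymethoxy)-4-methyl-6-prenylphenol | CC(C)=CCc1c(O)c(I)c(OCOC)c(C)c1OCOC
A3 | alternative 1 | 1-ethynyl-4-(methoxymethoxy)benzene | C#Cc1ccc(OCOC)cc1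
A4 | alternative 1 | carbon monoxide | [C-]#[O+]
A5 | alternative 2 | 4-methyl-2-prenyl-3,5-bis(triisopropylsilyloxy)phenol | CC(C)=CCc1c(O)cc(O[Si](C(C)C)(C(C)C)C(C)C)c(C)c1O[Si](C(C)C)(C(C)C)C(C)C
A6 | alternative 2 | 2-methyl-3-(triisopropylsilyloxy)cyclobut-2-en-1-one | CC1=C(O[Si](C(C)C)(C(C)C)C(C)C)CC1=O
A7 | alternative 2 | triisopropyl[(5-methylhex-4-en-1-yn-1-yl)oxy]silane | CC(C)=CCC#CO[Si](C(C)C)(C(C)C)C(C)C
A8 | alternative 3 | (S)-4'-O-methoxymethyl-6-methyl-8-prenylnaringenin | CC(C)=CCc1c(O)c(C)c(O)c2c1O[C@H](c1ccc(OCOC)cc1)CC2=O
A9 | alternative 3 | methyl 2,7-dimethyl-4-{(2S)-2-[4-(methoxymethoxy)phenyl]-4-oxo-3,4-dihydro-2H-pyran-6-yl}-3-oxooct-6-enoate | COC(=O)C(C)C(=O)C(CC=C(C)C)C1=CC(=O)C[C@@H](c2ccc(OCOC)cc2)O1
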